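4 questions stand on one flask, and I reckon the last two, the ratio of G to Z at 25 h and which of them leads, with one carried quantity.

| setting | ochre | green | flask |
|---|---|---|---|
| J | 0.10 M | 0.10 M | 0.10 M |
| L | 0.10 M | 0.10 M | 0.100 M |
| X | 0.090 M | 0.090 M | 0.0900 M |
| D | 3.4 mM | 7.5 mM | 5.00 mM |
| remark | run made earlier | run made earlier |  |
| time |  |  | 25 h |

| run | time / h | G / % | Z / % |
|---|---|---|---|
| ochre | 1.50 | 3 | 3 |
| ochre | 5.00 | 2 | 11 |
| ochre | 8.00 | 0 | 21 |
| ochre | 12.0 | 1 | 30 |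
| ochre | 20.0 | 2 | 39 |
| ochre | 25.0 | 1 | 45 |
| ochre | 30.0 | 0 | 51 |
| green | 1.50 | 2 | 2 |
| green | 5.00 | 4 | 15 |
| green | 8.00 | 5 | 19 |
| green | 12.0 | 1 | 29 |
| green | 20.0 | 5 | 40 |
| green | 25.0 | 5 | 46 |
| green | 30.0 | 0 | 51 |

(scatter of a reading: 2 percentage points)

- ratio of G to Z at 25 min
- ratio of G to Z at 3.0 h
- ratio of G to Z at 25 h
- which of G and Z there is more of at 25 h

G reads 0% to 5% in the two runs while Z climbs, so I work with the J left, which I take as the charge less G and Z. The flask's [D] of 5.00 mM lies between 3.4 mM and 7.5 mM, so I pool both runs from 5.00 h on and divide summed G by summed J left, which gives 0.0335. I carry this reading, with the scatter of the runs in it, as the standing share, [G] over [J] at fixed [L], a pre-equilibrium ratio. The two runs read Z at 45.5% on average at 25 h, and J and G divide the rest by that share, so my ratio is 0.0388, with Z ahead.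

The forecast gives 3, 0.35 and 0.04, with Z ahead, holding that “G scales roughly with D”. The flask gives 1.48, 0.377 and 0.0464, with Z ahead, at 2.13% G and 45.9% Z.

    J ⇌ E (K = 0.0180, k = 0.265 h⁻¹)
    L + E ⇌ G (K = 25.3 M⁻¹, k = 48.2 M⁻¹ h⁻¹)
    X + E → Z (k = 25.9 M⁻¹ h⁻¹)
    E + D → Q (k = 1.85 M⁻¹ h⁻¹)

In this flask [G]/[J] is 0.0382 at 2.50 h and 0.0419 at 25.0 h, while J falls from 87.8% to 50.9%. In the neighbouring flask with 0.15 M of X, 63.8% Z and 34.1% J stand at 25.0 h, so the share 0.0335 gives a ratio of 0.0179, and that flask shows 0.0213.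

The readings were generated by integration for an exercise; noise was put on by code.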